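The target is cut at the aryl ether bond O–C4′, which joins the C8 oxygen to ring B (the 3′-methoxy-substituted cinnamyl ring). Because C8 with its oxygen, C9 methyl and C7 carbonyl carbon maps directly onto (S)-lactic acid, a copper-catalysed O-arylation of the lactate-derived hydroxy Weinreb amide with the 4′-iodo-3′-methoxycinnamyl methyl ether forms this bond in one operation while the C8–O bond stays intact, so the chiral-pool centre is kept with retention. The precursor pair is thus a free secondary alcohol carrying C7 as an N-methoxy-N-methylamide and an aryl iodide carrying the finished (E)-9′-methoxypropenyl side chain. A single aryl Grignard addition then installs ring A (3,4,5-trimethoxyphenyl) at C7.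

Key step: step 6

Remark on the chemistry: neolignan numbering is used (C7 = ketone carbon, C8 = stereocentre, C9 = its methyl; primed locants for the cinnamyl unit). C8 is (S) in the target, and the CIP order O > C7 > C9 > H is the same in ethyl (S)-lactate, in both amides and in the ketone. The descriptor therefore stays (S) as long as no bond to C8 is broken; the planned structures were checked against this and need no change. Enantiomeric purity is to be monitored by chiral HPLC at 9 and 13 against racemic reference samples made from racemic ethyl lactate.

Step 1
Reactants: 1 ethyl (S)-lactate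
Product: 2 (S)-2-hydroxy-N-methoxy-N-methylpropanamide
Conditions: MeNH(OMe)·HCl (2.0 equiv), iPrMgCl (4.5 equiv), THF, −20 → 0 °C; sat. aq NH4Cl, exhaustive CH2Cl2 extraction
Reagents that add atoms: N,O-dimethylhydroxylamine hydrochloride, CNOC.Cl
Why: Weinreb amidation (Bodroux-type aminolysis of an ester by a chloromagnesium amide): the magnesium amide formed from the amine salt attacks the ester carbonyl while the lactate hydroxyl is only deprotonated, and since the resulting alkoxide disfavours removal of C8–H and no bond to C8 is broken, the (S) centre should be carried over unchanged.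

Step 2
Reactants: 3 4-bromo-3-methoxybenzaldehyde
Product: 4 ethyl (E)-3-(4-bromo-3-methoxyphenyl)prop-2-enoate
Conditions: (EtO)2P(O)CH2CO2Et (1.2 equiv), NaH (1.2 equiv), THF, 0 °C → rt
Reagents that add atoms: triethyl phosphonoacetate, CCOC(=O)CP(=O)(OCC)OCC
Why: Horner–Wadsworth–Emmons olefination: the stabilised phosphonate anion adds reversibly to the aromatic aldehyde and collapses through the more stable oxaphosphetane, which should give the (E)-cinnamate with high selectivity while the aryl bromide and the methoxy group are inert.

Step 3
Reactants: 4 ethyl (E)-3-(4-bromo-3-methoxyphenyl)prop-2-enoate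
Product: 5 (E)-3-(4-bromo-3-methoxyphenyl)prop-2-en-1-ol
Conditions: DIBAL-H (2.5 equiv), CH2Cl2, −78 → 0 °C; aq Rochelle salt
Reagents that add atoms: none
Why: DIBAL-H reduction of an α,β-unsaturated ester: the Lewis-acidic aluminium hydride delivers two hydrides to the carbonyl carbon (1,2-mode) at low temperature, so the allylic alcohol should form without conjugate reduction, alkene isomerisation or loss of the aryl bromide.

Step 4
Reactants: 5 (E)-3-(4-bromo-3-methoxyphenyl)prop-2-en-1-ol
Product: 7 (E)-1-bromo-2-methoxy-4-(3-methoxyprop-1-enyl)benzene, via sodium alkoxide 6 (not isolated)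
Conditions: NaH (1.3 equiv), THF, 0 °C; then MeI (1.5 equiv), 0 °C → rt
Reagents that add atoms: iodomethane, CI
Why: Williamson ether synthesis: sodium hydride converts the only acidic group into the primary allylic alkoxide, which is methylated by iodomethane in an SN2 reaction, and nothing else in the molecule is electrophilic or acidic under these conditions.

Step 5
Reactants: 7 (E)-1-bromo-2-methoxy-4-(3-methoxyprop-1-enyl)benzene
Product: 8 (E)-1-iodo-2-methoxy-4-(3-methoxyprop-1-enyl)benzene
Conditions: NaI (2 equiv), CuI (5 mol%), trans-N,N′-dimethylcyclohexane-1,2-diamine (10 mol%), 1,4-dioxane, 110 °C, Ar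
Reagents that add atoms: sodium iodide, [Na+].[I-]
Why: Copper-catalysed aromatic Finkelstein reaction (aryl halogen exchange): diamine-ligated copper(I) swaps bromide for iodide at C4′ and the equilibrium is drawn to the aryl iodide because sodium bromide is far less soluble in dioxane than sodium iodide, while the ether groups and the trans alkene are spectators and no carbonyl or Michael acceptor is present that could consume the diamine.

Step 6
Reactants: 2 (S)-2-hydroxy-N-methoxy-N-methylpropanamide (1.5 equiv); 8 (E)-1-iodo-2-methoxy-4-(3-methoxyprop-1-enyl)benzene (1.0 equiv)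
Product: 9 (S)-N-methoxy-2-[2-methoxy-4-((E)-3-methoxyprop-1-enyl)phenoxy]-N-methylpropanamide
Conditions: CuI (10 mol%), 3,4,7,8-tetramethyl-1,10-phenanthroline (20 mol%), Cs2CO3 (1.5 equiv), 4 Å MS, toluene, 80–90 °C, Ar
Reagents that add atoms: none
Why: This is an Ullmann-type copper-catalysed C–O cross-coupling of a secondary aliphatic alcohol with an aryl iodide, a known reaction type: the carbonate turns the hydroxyl of 2 into a phenanthroline-ligated copper(I) alkoxide, the C–I bond of 8 is activated at copper, and reductive elimination forms the O–C4′ bond and returns copper(I). No ring is closed and no stereocentre is created; none of the four bonds at C8 is broken, so the (S) configuration of the lactate should pass into 9 with retention. The selectivity required is O-arylation without epimerisation at C8, without oxidation of the alcohol and without hydrodeiodination of 8. It is secured by the amide oxidation level at C7, which keeps C8–H far less acidic than in an ester or ketone, by the weak and poorly soluble base in toluene, by the iodide leaving group, which allows a moderate temperature, and by the reluctance of copper alkoxides toward β-hydride elimination. The tertiary amide has no N–H that could be arylated, the allylic ether and trans alkene of 8 are not addressed by the catalyst, and the excess of the cheap, water-soluble amide 2 should drive the valuable iodide to full conversion and is washed out afterwards.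

Step 7
Reactants: 9 (S)-N-methoxy-2-[2-methoxy-4-((E)-3-methoxyprop-1-enyl)phenoxy]-N-methylpropanamide; 10 5-bromo-1,2,3-trimethoxybenzene (1.4 equiv)
Product: 13 (S)-2-[2-methoxy-4-((E)-3-methoxyprop-1-enyl)phenoxy]-1-(3,4,5-trimethoxyphenyl)propan-1-one, via aryl Grignard reagent 11 (not isolated), via magnesium hemiaminal chelate 12 (not isolated)
Conditions: 10, Mg turnings (cat. I2), THF, 45 °C; solution added to 9, THF, −20 → 0 °C; inverse quench into sat. aq NH4Cl, 0 °C
Reagents that add atoms: none
Why: Weinreb ketone synthesis: the aryl Grignard reagent made by magnesium insertion adds once to the N-methoxy-N-methylamide, the five-membered magnesium chelate holds the tetrahedral stage so that no ketone is exposed to the organometallic, and the cold inverse quench into ammonium chloride buffer destroys the excess reagent before the ketone is released, so over-addition and base-induced epimerisation at C8 should both be avoided.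

Compound list
1 | ethyl (S)-lactate | CCOC(=O)[C@H](C)O | starting material
2 | (S)-2-hydroxy-N-methoxy-N-methylpropanamide | C[C@H](O)C(=O)N(C)OC | intermediate
3 | 4-bromo-3-methoxybenzaldehyde | COc1cc(C=O)ccc1Br | starting material
4 | ethyl (E)-3-(4-bromo-3-methoxyphenyl)prop-2-enoate | CCOC(=O)/C=C/c1ccc(Br)c(OC)c1 | intermediate
5 | (E)-3-(4-bromo-3-methoxyphenyl)prop-2-en-1-ol | OC/C=C/c1ccc(Br)c(OC)c1 | intermediate
6 | sodium (E)-3-(4-bromo-3-methoxyphenyl)prop-2-en-1-olate (not isolated) | [Na+].[O-]C/C=C/c1ccc(Br)c(OC)c1 | intermediate
7 | (E)-1-bromo-2-methoxy-4-(3-methoxyprop-1-enyl)benzene | COC/C=C/c1ccc(Br)c(OC)c1 | intermediate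
8 | (E)-1-iodo-2-methoxy-4-(3-methoxyprop-1-enyl)benzene | COC/C=C/c1ccc(I)c(OC)c1 | intermediate
9 | (S)-N-methoxy-2-[2-methoxy-4-((E)-3-methoxyprop-1-enyl)phenoxy]-N-methylpropanamide | COC/C=C/c1ccc(O[C@@H](C)C(=O)N(C)OC)c(OC)c1 | intermediate
10 | 5-bromo-1,2,3-trimethoxybenzene | COc1cc(Br)cc(OC)c1OC | starting material
11 | 3,4,5-trimethoxyphenylmagnesium bromide (not isolated) | COc1cc([Mg]Br)cc(OC)c1OC | intermediate
12 | bromomagnesium salt of the tetrahedral adduct at C7, (S) at C8, C7 configuration undefined (not isolated) | COC/C=C/c1ccc(O[C@@H](C)C(O[Mg]Br)(N(C)OC)c2cc(OC)c(OC)c(OC)c2)c(OC)c1 | intermediate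
13 | (8S,7′E)-3,4,5,3′,9′-pentamethoxy-7-oxo-8-O-4′-neolignan = (S)-2-[2-methoxy-4-((E)-3-methoxyprop-1-enyl)phenoxy]-1-(3,4,5-trimethoxyphenyl)propan-1-one | COC/C=C/c1ccc(O[C@@H](C)C(=O)c2cc(OC)c(OC)c(OC)c2)c(OC)c1 | target

Total step count: 7
Longest linear sequence: 6 steps (3 → 4 → 5 → 7 → 8 → 9 → 13; steps 2–7). Step 1 is the one-step side branch to 2.

Steps most likely to fail

1. Step 6. The chelating α-alkoxy amide may sequester copper so that the coupling stalls, and prolonged heating with carbonate may erode the configuration at C8. In the fallback the same ether is made by SN2 at C8 instead of arylation at oxygen. It sets out from bromide 7: palladium-catalysed hydroxylation (Pd2(dba)3, tBuXPhos, KOH, dioxane/H2O, 100 °C) should give (E)-2-methoxy-4-(3-methoxyprop-1-enyl)phenol F1. The enantiomeric amide (R)-2-hydroxy-N-methoxy-N-methylpropanamide F2 would be made from commercial methyl (R)-lactate, COC(=O)[C@@H](C)O, under the conditions of step 1. Mitsunobu etherification of F1 with F2 (PPh3, DIAD, toluene, 0 °C → rt) proceeds with inversion at C8 and comes back to the route at 9.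

2. Step 7. The Grignard reagent may act as a base toward C8–H, returning partly racemised amide, or the ketone may epimerise during release from the chelate and isolation. In the fallback the C7–C1 bond is formed at the aldehyde oxidation level. It sets out from 9: DIBAL-H (THF, −78 °C) should give (S)-2-[2-methoxy-4-((E)-3-methoxyprop-1-enyl)phenoxy]propanal F3, used crude at once. Addition of Grignard reagent 11 at −78 °C should give (2S)-2-[2-methoxy-4-((E)-3-methoxyprop-1-enyl)phenoxy]-1-(3,4,5-trimethoxyphenyl)propan-1-ol F4 as a mixture of C7 epimers, which does not matter. Dess–Martin oxidation (NaHCO3-buffered, CH2Cl2, 0 °C) under non-basic conditions comes back to the route at 13.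

3. Step 5. The halogen exchange is an equilibrium and may stop short of full conversion, leaving a bromide/iodide mixture that cannot be separated, or the long heating with copper may degrade the cinnamyl ether. In the fallback iodine is introduced by halogen–metal exchange. It sets out from 7: n-BuLi (THF, −78 °C) should give [2-methoxy-4-((E)-3-methoxyprop-1-enyl)phenyl]lithium F5, which is quenched at −78 °C with I2 and comes back to the route at 8.

Further compounds
F1 | step 6 | (E)-2-methoxy-4-(3-methoxyprop-1-enyl)phenol | COC/C=C/c1ccc(O)c(OC)c1
F2 | step 6 | (R)-2-hydroxy-N-methoxy-N-methylpropanamide | C[C@@H](O)C(=O)N(C)OC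
F3 | step 7 | (S)-2-[2-methoxy-4-((E)-3-methoxyprop-1-enyl)phenoxy]propanal | COC/C=C/c1ccc(O[C@@H](C)C=O)c(OC)c1
F4 | step 7 | (2S)-2-[2-methoxy-4-((E)-3-methoxyprop-1-enyl)phenoxy]-1-(3,4,5-trimethoxyphenyl)propan-1-ol (C1 epimer mixture) | COC/C=C/c1ccc(O[C@@H](C)C(O)c2cc(OC)c(OC)c(OC)c2)c(OC)c1
F5 | step 5 | [2-methoxy-4-((E)-3-methoxyprop-1-enyl)phenyl]lithium | COC/C=C/c1ccc([Li])c(OC)c1
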